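A direct plan would take quercetin A1, mask the ring B catechol as diphenylmethylene ketal A2, methylate 3-OH to 3-methyl ether A3, brominate C6 and C8 to dibromide A4, exchange both bromides for methoxide (NaOMe, CuBr) and hydrolyse the ketal to 5,7,3',4'-tetrahydroxy-3,6,8-trimethoxyflavone A5, and finally methoxylate C6' of ring B by anodic oxidation in methanol. Its weakest steps would be the mono-methylation of 3-OH, because the more acidic 7-OH would compete; the double bromide-to-methoxide exchange on a free 5,7-diphenol, where hydrodebromination and half-exchange would give mixtures that are hard to separate; and the closing oxidative methoxylation of ring B, which is unprecedented on a flavone and exposed to over-oxidation of the electron-rich ring A.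

The route disconnects ring C at two bonds, C4–C4a and O1–C2, into a mirror-symmetric ring A resorcinol and an α-methoxy aroylacetate that carries C2, C3, C4 and ring B. In one operation a thermal acylketene annulation acylates the only unsubstituted carbon of ring A (future C4a), which lies between two equivalent hydroxyls, and closes the pyranone; either hydroxyl gives the same flavone and the other is left as 5-OH. Because all four methoxy groups (C3, C6, C8, C2') arrive inside the building blocks, no polyphenol has to be methylated selectively, no bromide is exchanged for methoxide, and ring B is never oxidised on the flavone.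

Key step: step 8

Assumption: the target is achiral (no stereocentre, no hindered axis), so the steps only have to control regiochemistry.

Step 1
Reactants: 1 2,6-dimethoxyphenol (syringol)
Product: 2 2-(benzyloxy)-1,3-dimethoxybenzene
Conditions: BnBr (1.1 equiv), K2CO3 (1.5 equiv), DMF, 60 °C
Reagents that add atoms: benzyl bromide, BrCc1ccccc1
Why: Williamson ether synthesis; capping the strongly para-directing OH as a benzyl ether leaves the two OMe groups to direct the next step, and the benzyl group leaves in the last step together with those of ring B.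

Step 2
Reactants: 2 2-(benzyloxy)-1,3-dimethoxybenzene
Product: 3 3-(benzyloxy)-1,5-dibromo-2,4-dimethoxybenzene
Conditions: NBS (2.1 equiv), MeCN, 0 °C to rt, dark
Reagents that add atoms: N-bromosuccinimide, O=C1CCC(=O)N1Br
Why: Electrophilic aromatic bromination; C4 and C6 of 2 are each ortho to one OMe and para to the other, whereas C5 is meta to both and para only to the central benzyloxy group, which is twisted out of conjugation by its two ortho neighbours.

Step 3
Reactants: 3 3-(benzyloxy)-1,5-dibromo-2,4-dimethoxybenzene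
Product: 4 5-(benzyloxy)-4,6-dimethoxybenzene-1,3-diol
Conditions: Pd2(dba)3 (2 mol%), tBuXPhos (8 mol%), KOH (6 equiv), 1,4-dioxane/H2O 1:1, 100 °C, Ar; then aq. HCl, 0 °C, Ar
Reagents that add atoms: potassium hydroxide, [K+].[OH-]
Why: Palladium-catalysed hydroxylation of aryl bromides with KOH (Buchwald–Hartwig-type C–O coupling); the bulky di-tert-butylbiarylphosphine should make C–O reductive elimination from the arylpalladium hydroxide faster than diaryl ether formation at both C–Br bonds, and the methyl and benzyl ethers are inert to hot aqueous base.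

Step 4
Reactants: 5 3,4-bis(benzyloxy)benzaldehyde
Product: 7 3,4-bis(benzyloxy)phenol, via aryl formate 6 (not isolated)
Conditions: mCPBA (1.3 equiv), CH2Cl2, rt; aq. NaHCO3 wash; then K2CO3 (cat.), MeOH, rt
Reagents that add atoms: 3-chloroperoxybenzoic acid, O=C(OO)c1cccc(Cl)c1
Why: Dakin-type Baeyer–Villiger oxidation; the electron-rich aryl group migrates in the Criegee intermediate to give the aryl formate, which is methanolysed to the phenol.

Step 5
Reactants: 7 3,4-bis(benzyloxy)phenol
Product: 8 1,2-bis(benzyloxy)-4-methoxybenzene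
Conditions: MeI (1.5 equiv), K2CO3 (2 equiv), acetone, reflux
Reagents that add atoms: iodomethane, CI
Why: Williamson ether synthesis on the only free hydroxyl, which fixes the future 2'-OMe on a simple monophenol.

Step 6
Reactants: 8 1,2-bis(benzyloxy)-4-methoxybenzene
Product: 9 1-[4,5-bis(benzyloxy)-2-methoxyphenyl]-2-methoxyethan-1-one
Conditions: MeOCH2CO2H (1.3 equiv), (CF3CO)2O (1.6 equiv), CH2Cl2, 0 °C to rt
Reagents that add atoms: methoxyacetic acid, COCC(=O)O
Why: Friedel–Crafts acylation through the mixed trifluoroacetic anhydride; C5 of 8 is ortho to OMe and para to a benzyloxy group and is the only doubly activated site not flanked on both sides, and the absence of a Lewis acid spares the benzyl ethers.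

Step 7
Reactants: 9 1-[4,5-bis(benzyloxy)-2-methoxyphenyl]-2-methoxyethan-1-one
Product: 10 methyl 3-[4,5-bis(benzyloxy)-2-methoxyphenyl]-2-methoxy-3-oxopropanoate
Conditions: NaH (2.5 equiv), (MeO)2CO (5 equiv), THF, reflux; then AcOH, 0 °C
Reagents that add atoms: dimethyl carbonate, COC(=O)OC
Why: Claisen condensation (C-methoxycarbonylation) of the ketone enolate with a carbonate, pulled forward by deprotonation of the β-keto ester at its one remaining α-hydrogen.

Step 8
Reactants: 4 5-(benzyloxy)-4,6-dimethoxybenzene-1,3-diol; 10 methyl 3-[4,5-bis(benzyloxy)-2-methoxyphenyl]-2-methoxy-3-oxopropanoate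
Product: 13 7-(benzyloxy)-2-[4,5-bis(benzyloxy)-2-methoxyphenyl]-5-hydroxy-3,6,8-trimethoxy-4H-chromen-4-one, via aroylketene 11 (not isolated), via 1,3-diketone 12 (not isolated)
Conditions: 4 (1.0 equiv), 10 (1.3 equiv), Ph2O (2 mol/L), 230 °C (microwave or metal bath), Ar stream, about 20 min, MeOH and H2O distilled off
Reagents that add atoms: none
Why: On heating, the enol of 10 should lose methanol through a six-membered transition state to give the α-methoxy aroylketene 11, whose ketene carbon is attacked by C2 of resorcinol 4 (directly, or after reversible O-acylation and thermal return of the ketene) to give the 2,6-dihydroxyaryl 1,3-diketone 12. The closest known reaction type is the Mentzer-type thermal chromone synthesis, the catalyst-free condensation of phloroglucinol with aroylacetic esters to 5,7-dihydroxyflavones. Ring C then closes by 6-exo-trig addition of a phenolic oxygen of 12 to the ring B ketone and loss of water, so the C4–C4a bond is made at carbon before the heteroatom closes. No stereocentre is formed, since the CH(OMe) carbon of 10 and 12 ends as sp2 C3. The step needs C- over O-acylation, chromone over coumarin, and a single regioisomer. C2 of 4 is the only unsubstituted ring carbon and is ortho to both hydroxyls and para to the benzyloxy group, O-acylation is reversible at this temperature while C-acylation is not, the two hydroxyls are related by the mirror plane through C2 and C5 so either closure gives the same flavone with the other left as the chelated 5-OH, and Pechmann-type attack on the ketone is disfavoured without acid because that carbonyl is deactivated by its 2-methoxy and 4-benzyloxy donors.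

Step 9
Reactants: 13 7-(benzyloxy)-2-[4,5-bis(benzyloxy)-2-methoxyphenyl]-5-hydroxy-3,6,8-trimethoxy-4H-chromen-4-one
Product: 14 5,7,4',5'-tetrahydroxy-3,6,8,2'-tetramethoxyflavone
Conditions: H2 (1 atm), 10% Pd/C, THF/MeOH 1:1, rt; filtered and concentrated under Ar
Reagents that add atoms: none
Why: Hydrogenolysis of three benzyl aryl ethers over palladium; the tetrasubstituted C2=C3 bond, the C4 carbonyl and the four methyl ethers should be untouched at 1 atm and rt, and the free catechol is kept from air during work-up.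

**Compound list**
1 | 2,6-dimethoxyphenol (syringol) | COc1cccc(OC)c1O | starting material
2 | 2-(benzyloxy)-1,3-dimethoxybenzene | COc1cccc(OC)c1OCc1ccccc1 | intermediate
3 | 3-(benzyloxy)-1,5-dibromo-2,4-dimethoxybenzene | COc1c(Br)cc(Br)c(OC)c1OCc1ccccc1 | intermediate
4 | 5-(benzyloxy)-4,6-dimethoxybenzene-1,3-diol | COc1c(O)cc(O)c(OC)c1OCc1ccccc1 | intermediate
5 | 3,4-bis(benzyloxy)benzaldehyde | O=Cc1ccc(OCc2ccccc2)c(OCc2ccccc2)c1 | starting material
6 | 3,4-bis(benzyloxy)phenyl formate (not isolated) | O=COc1ccc(OCc2ccccc2)c(OCc2ccccc2)c1 | intermediate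
7 | 3,4-bis(benzyloxy)phenol | Oc1ccc(OCc2ccccc2)c(OCc2ccccc2)c1 | intermediate
8 | 1,2-bis(benzyloxy)-4-methoxybenzene | COc1ccc(OCc2ccccc2)c(OCc2ccccc2)c1 | intermediate
9 | 1-[4,5-bis(benzyloxy)-2-methoxyphenyl]-2-methoxyethan-1-one | COCC(=O)c1cc(OCc2ccccc2)c(OCc2ccccc2)cc1OC | intermediate
10 | methyl 3-[4,5-bis(benzyloxy)-2-methoxyphenyl]-2-methoxy-3-oxopropanoate | COC(=O)C(OC)C(=O)c1cc(OCc2ccccc2)c(OCc2ccccc2)cc1OC | intermediate
11 | 3-[4,5-bis(benzyloxy)-2-methoxyphenyl]-2-methoxy-3-oxoprop-1-en-1-one (α-methoxy aroylketene, not isolated) | COC(=C=O)C(=O)c1cc(OCc2ccccc2)c(OCc2ccccc2)cc1OC | intermediate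
12 | 1-[4-(benzyloxy)-2,6-dihydroxy-3,5-dimethoxyphenyl]-3-[4,5-bis(benzyloxy)-2-methoxyphenyl]-2-methoxypropane-1,3-dione (not isolated) | COC(C(=O)c1c(O)c(OC)c(OCc2ccccc2)c(OC)c1O)C(=O)c1cc(OCc2ccccc2)c(OCc2ccccc2)cc1OC | intermediate
13 | 7-(benzyloxy)-2-[4,5-bis(benzyloxy)-2-methoxyphenyl]-5-hydroxy-3,6,8-trimethoxy-4H-chromen-4-one | COc1cc(OCc2ccccc2)c(OCc2ccccc2)cc1-c1oc2c(OC)c(OCc3ccccc3)c(OC)c(O)c2c(=O)c1OC | intermediate
14 | 5,7,4',5'-tetrahydroxy-3,6,8,2'-tetramethoxyflavone | COc1cc(O)c(O)cc1-c1oc2c(OC)c(O)c(OC)c(O)c2c(=O)c1OC | target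

Total step count: 9. Longest linear sequence: 6 steps (steps 4 to 9); the ring A branch (steps 1 to 3) joins at step 8.

Steps most likely to fail:

1. Step 8 (key annulation). The acylketene could be lost to dimerisation, O-acylation might not funnel to C-acylation at the crowded carbon between two hydroxyls, or the aryl ester could close in the Pechmann sense to a coumarin. Thermal loss of a benzyl group would be harmless, since all are removed in step 9. The fallback is the classical ketone route, setting out from 4 and 8 and coming back at 12. Hoesch acylation of 4 with methoxyacetonitrile (ZnCl2, HCl gas, Et2O, 0 °C) would give 1-[4-(benzyloxy)-2,6-dihydroxy-3,5-dimethoxyphenyl]-2-methoxyethan-1-iminium chloride F1, which warm water would hydrolyse to 1-[4-(benzyloxy)-2,6-dihydroxy-3,5-dimethoxyphenyl]-2-methoxyethan-1-one F2. Vilsmeier–Haack formylation of 8 (POCl3, DMF) would give 4,5-bis(benzyloxy)-2-methoxybenzaldehyde F3, and Pinnick oxidation (NaClO2, NaH2PO4, 2-methyl-2-butene) would give 4,5-bis(benzyloxy)-2-methoxybenzoic acid F4. Esterification of one of the two equivalent hydroxyls of F2 with F4 (EDC·HCl, DMAP, CH2Cl2) would give 3-(benzyloxy)-5-hydroxy-2,4-dimethoxy-6-(methoxyacetyl)phenyl 4,5-bis(benzyloxy)-2-methoxybenzoate F5. Its Baker–Venkataraman rearrangement (LiN(SiMe3)2, THF, −20 °C) would re-enter the route at diketone 12, and TsOH in toluene at 80 °C would dehydrate 12 to 13.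

2. Step 3 (double hydroxylation). After the first C–O bond forms, the electron-rich bromophenoxide may add only slowly to the catalyst, so the reaction could stall at the monophenol, lose bromine to hydrogen, or form diaryl ethers. The fallback sets out from 3 and comes back at 4. Miyaura borylation (B2pin2, Pd(dppf)Cl2, KOAc, 1,4-dioxane, 90 °C) would give 2,2'-[5-(benzyloxy)-4,6-dimethoxy-1,3-phenylene]bis(4,4,5,5-tetramethyl-1,3,2-dioxaborolane) F6, and oxidation of both C–B bonds (H2O2, NaOH, THF/H2O, 0 °C, Ar) would give 4.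

3. Step 7 (C-methoxycarbonylation). The hindered, chelated enolate could be acylated on oxygen, react incompletely, or the product could revert by retro-Claisen cleavage. The fallback sets out from 8 and comes back at 10, installing the methoxy group last. Friedel–Crafts acylation of 8 with methyl 3-chloro-3-oxopropanoate (SnCl4, CH2Cl2, −20 °C) would give methyl 3-[4,5-bis(benzyloxy)-2-methoxyphenyl]-3-oxopropanoate F7. Regitz diazo transfer (4-acetamidobenzenesulfonyl azide, Et3N, MeCN) would give methyl 3-[4,5-bis(benzyloxy)-2-methoxyphenyl]-2-diazo-3-oxopropanoate F8, and Rh2(OAc)4-catalysed carbenoid O–H insertion into methanol (CH2Cl2/MeOH, rt) would give 10.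

**Further compounds**
F1 | step 8 | 1-[4-(benzyloxy)-2,6-dihydroxy-3,5-dimethoxyphenyl]-2-methoxyethan-1-iminium chloride | COCC(=[NH2+])c1c(O)c(OC)c(OCc2ccccc2)c(OC)c1O.[Cl-]
F2 | step 8 | 1-[4-(benzyloxy)-2,6-dihydroxy-3,5-dimethoxyphenyl]-2-methoxyethan-1-one | COCC(=O)c1c(O)c(OC)c(OCc2ccccc2)c(OC)c1O
F3 | step 8 | 4,5-bis(benzyloxy)-2-methoxybenzaldehyde | COc1cc(OCc2ccccc2)c(OCc2ccccc2)cc1C=O
F4 | step 8 | 4,5-bis(benzyloxy)-2-methoxybenzoic acid | COc1cc(OCc2ccccc2)c(OCc2ccccc2)cc1C(=O)O
F5 | step 8 | 3-(benzyloxy)-5-hydroxy-2,4-dimethoxy-6-(methoxyacetyl)phenyl 4,5-bis(benzyloxy)-2-methoxybenzoate | COCC(=O)c1c(O)c(OC)c(OCc2ccccc2)c(OC)c1OC(=O)c1cc(OCc2ccccc2)c(OCc2ccccc2)cc1OC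
F6 | step 3 | 2,2'-[5-(benzyloxy)-4,6-dimethoxy-1,3-phenylene]bis(4,4,5,5-tetramethyl-1,3,2-dioxaborolane) | COc1c(B2OC(C)(C)C(C)(C)O2)cc(B2OC(C)(C)C(C)(C)O2)c(OC)c1OCc1ccccc1
F7 | step 7 | methyl 3-[4,5-bis(benzyloxy)-2-methoxyphenyl]-3-oxopropanoate | COC(=O)CC(=O)c1cc(OCc2ccccc2)c(OCc2ccccc2)cc1OC
F8 | step 7 | methyl 3-[4,5-bis(benzyloxy)-2-methoxyphenyl]-2-diazo-3-oxopropanoate | COC(=O)C(=[N+]=[N-])C(=O)c1cc(OCc2ccccc2)c(OCc2ccccc2)cc1OC
A1 | direct plan | quercetin | O=c1c(O)c(-c2ccc(O)c(O)c2)oc2cc(O)cc(O)c12
A2 | direct plan | 2-(2,2-diphenyl-1,3-benzodioxol-5-yl)-3,5,7-trihydroxy-4H-chromen-4-one | O=c1c(O)c(-c2ccc3OC(c4ccccc4)(c4ccccc4)Oc3c2)oc2cc(O)cc(O)c12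
A3 | direct plan | 2-(2,2-diphenyl-1,3-benzodioxol-5-yl)-5,7-dihydroxy-3-methoxy-4H-chromen-4-one | COc1c(-c2ccc3OC(c4ccccc4)(c4ccccc4)Oc3c2)oc2cc(O)cc(O)c2c1=O
A4 | direct plan | 6,8-dibromo-2-(2,2-diphenyl-1,3-benzodioxol-5-yl)-5,7-dihydroxy-3-methoxy-4H-chromen-4-one | COc1c(-c2ccc3OC(c4ccccc4)(c4ccccc4)Oc3c2)oc2c(Br)c(O)c(Br)c(O)c2c1=O
A5 | direct plan | 2-(3,4-dihydroxyphenyl)-5,7-dihydroxy-3,6,8-trimethoxy-4H-chromen-4-one | COc1c(-c2ccc(O)c(O)c2)oc2c(OC)c(O)c(OC)c(O)c2c1=O
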